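A direct plan would take the whole flavonol skeleton from kaempferol A1 and only redecorate it: double benzylation to kaempferol 7,4'-dibenzyl ether A2, 3-O-methylation to the 3-methyl ether A3, dibromination at C6 and C8 to the 6,8-dibromide A4, copper-mediated exchange of both bromides for methoxide to the 6,8-dimethoxy compound A5, then hydrogenolysis to the target. Its weakest steps would be:
- The site-selective double benzylation of the tetraphenol A1 to A2. The 3-OH is hardly less acidic than the 4'-OH, so 3,7-, 7,4'- and tris-ethers would form together and every later step would rest on a separation of polar isomers.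
- The twofold bromide-to-methoxide exchange that turns A4 into A5. Both C–Br bonds are flanked by two oxygen substituents, and hot NaOMe with CuBr also reduces aryl bromides, opens the pyrone ring and attacks benzyl ethers. The two methoxy groups that define ring A would come from the least reliable step, late in the sequence.
- The sequence from A1 through A3 and A4 to A5 as a whole. Five steps of protection, halogenation and exchange would form no bond of the skeleton and would depend on a costly natural flavonol.

**Retrosynthetic overview**
- Ring A (C4a–C5–C6–C7–C8–C8a, the fully substituted benzene with OH, OMe, OH, OMe on C5 to C8) is built last from an open chain. The cuts are C4a–C5 and C8–C8a, giving a four-carbon diene (C5 to C8, each carbon already carrying its final oxygen) and a ring C pyranone whose C5=C6 bond becomes C4a=C8a.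
- The diene is the bis(trimethylsilyl) dienol ether of methyl 2,4-dimethoxy-3-oxobutanoate, the Claisen dimer of methyl methoxyacetate. The dienophile is 2-[4-(benzyloxy)phenyl]-3-methoxy-5-(phenylsulfinyl)-4-pyranone, made from a β-keto sulfoxide, an amide acetal and 4-(benzyloxy)benzoyl chloride.
- Ring order: ring B is bought, ring C closes by enaminone acylation and cyclisation, ring A closes last by Diels–Alder reaction and aromatisation (loss of benzenesulfenic acid and methanol).
- Because the ring construction places every ring A substituent, no phenol has to be told from another, no C–Br bond is exchanged for C–OMe, and one benzyl group (4'-OH) is the only protecting group.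

Key step: step 7

Remark: the target has no stereocentre. The sulfoxide in 6, 7, 9, 11 and 12 is racemic, and the stereocentres of 2, 13 and 14 are uncontrolled and are destroyed later, so these SMILES carry no configuration.

Step 1
Reactants: 1 methyl methoxyacetate (2 equiv)
Product: 2 methyl 2,4-dimethoxy-3-oxobutanoate
Conditions: NaH (0.55 equiv per ester), THF, cat. MeOH, 0 to 60 °C; then 1 M HCl
Reagents that add atoms: methyl methoxyacetate (second equivalent), COCC(=O)OC
Why: Claisen self-condensation of an ester with two α-hydrogens, driven by deprotonation of the β-keto ester product; the new C2 centre is racemic and becomes sp2 in step 2.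

Step 2
Reactants: 2 methyl 2,4-dimethoxy-3-oxobutanoate; 3 chlorotrimethylsilane
Product: 4 methyl 2,4-dimethoxy-3-(trimethylsilyloxy)but-2-enoate
Conditions: Me3SiCl (1.5 equiv), Et3N (1.6 equiv), toluene, 20 °C; filtration under Ar, concentration
Reagents that add atoms: chlorotrimethylsilane, C[Si](C)(C)Cl
Why: O-silylation of the β-keto ester by soft enolisation should give the conjugated silyl enol ether; a regioisomeric enol ether would lead to the same diene in step 3.

Step 3
Reactants: 4 methyl 2,4-dimethoxy-3-(trimethylsilyloxy)but-2-enoate; 3 chlorotrimethylsilane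
Product: 5 (3Z)-1,2,4-trimethoxy-1,3-bis(trimethylsilyloxy)buta-1,3-diene
Conditions: LiN(iPr)2 (1.3 equiv), THF, −78 °C; Me3SiCl (1.4 equiv), −78 to 20 °C; hexane, filtration under Ar; used crude
Reagents that add atoms: chlorotrimethylsilane, C[Si](C)(C)Cl
Why: γ-deprotonation of the β-silyloxy acrylate and O-silylation of the extended ester enolate is the standard two-stage preparation of 1-alkoxy-1,3-bis(silyloxy)butadienes; allylic strain with the C2 substituent should place the C4 methoxy group cis to the C3 silyloxy group (3Z), on the outer side of the s-cis diene.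

Step 4
Reactants: 6 methyl phenyl sulfoxide; 1 methyl methoxyacetate
Product: 7 1-methoxy-3-(phenylsulfinyl)propan-2-one
Conditions: 6 (2.1 equiv), LiN(iPr)2 (2.1 equiv), THF, −78 °C; 1 (1.0 equiv), −78 to 0 °C; then 1 M HCl
Reagents that add atoms: methyl methoxyacetate, COCC(=O)OC
Why: acylation of an α-sulfinyl carbanion by an ester (β-keto sulfoxide synthesis); the second equivalent of carbanion deprotonates the product and shields it from further attack.

Step 5
Reactants: 7 1-methoxy-3-(phenylsulfinyl)propan-2-one; 8 N,N-dimethylformamide dimethyl acetal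
Product: 9 4-(dimethylamino)-1-methoxy-3-(phenylsulfinyl)but-3-en-2-one
Conditions: Me2NCH(OMe)2 (1.3 equiv), toluene, 20 to 50 °C
Reagents that add atoms: N,N-dimethylformamide dimethyl acetal, COC(OC)N(C)C
Why: the amide acetal condenses with the most acidic methylene, the one between the sulfinyl and carbonyl groups, to give the push–pull enaminone; the CH2OMe group is far less acidic and is kept for step 6.

Step 6
Reactants: 9 4-(dimethylamino)-1-methoxy-3-(phenylsulfinyl)but-3-en-2-one; 10 4-(benzyloxy)benzoyl chloride
Product: 12 2-[4-(benzyloxy)phenyl]-3-methoxy-5-(phenylsulfinyl)-4H-pyran-4-one, via aminomethylene diketone 11 (not isolated)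
Conditions: LiN(SiMe3)2 (2.2 equiv), THF, −78 °C; 10 (1.05 equiv), −78 to −20 °C; then 2 M HCl, 20 to 45 °C
Reagents that add atoms: 4-(benzyloxy)benzoyl chloride, O=C(Cl)c1ccc(OCc2ccccc2)cc1
Why: the kinetic α'-enolate of the vinylogous amide is C-acylated by the aroyl chloride, and on acidification the aryl ketone enol adds to the aminomethylene carbon and expels dimethylamine (6-endo addition–elimination), the established enaminone route to 4-pyranones.

Step 7
Reactants: 12 2-[4-(benzyloxy)phenyl]-3-methoxy-5-(phenylsulfinyl)-4H-pyran-4-one; 5 (3Z)-1,2,4-trimethoxy-1,3-bis(trimethylsilyloxy)buta-1,3-diene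
Product: 15 2-[4-(benzyloxy)phenyl]-5,7-dihydroxy-3,6,8-trimethoxy-4H-chromen-4-one, via cis-fused sulfinyl cycloadduct 13 (not isolated), via 5,8-dihydrochromenone 14 (not isolated)
Conditions: 5 (2.5 equiv), toluene, Ar, no Lewis acid, 20 to 60 °C, then 100 °C; then 1 M HCl, THF, 20 °C
Reagents that add atoms: (3Z)-1,2,4-trimethoxy-1,3-bis(trimethylsilyloxy)buta-1,3-diene, CO/C=C(\O[Si](C)(C)C)C(OC)=C(OC)O[Si](C)(C)C
Why: Proposed new method: a normal-demand [4+2] cycloaddition between ketene-acetal diene 5 and the sulfinyl-activated C5=C6 bond of pyranone 12 (asynchronous, the CH(OMe) terminus of 5 bonding first to the vinylogous-ester carbon C6) should close ring A as a six-membered carbocycle by forming C8–C8a and C4a–C5 in one operation. The closest known reaction types are the regiospecific annulation of 1-alkoxy-1,3-bis(silyloxy)butadienes onto halo- and sulfinylquinones with loss of HX and methanol, and the Diels–Alder reactions of 3-acceptor-substituted chromones with silyloxydienes that give xanthones; new is their union on a 5-sulfinyl-4-pyranone with a tetraoxygenated diene. The cis ring fusion of 13 places the sulfinyl group syn to H8a, so thermal syn-elimination of benzenesulfenic acid should give 14 and restore the pyranone; acid then expels methanol across C5/C8 and cleaves the silyl ethers, so C5 and C7 emerge as OH and C6 and C8 as OMe with no differentiation step. The step needs regioselectivity, which polarity secures: the nucleophilic diene terminus C4 attacks the β-carbon of the keto vinyl sulfoxide, and the tetrasubstituted, donor-substituted C2=C3 bond of 12 should not compete. The stereocentres of 13 are not controlled and vanish on aromatisation.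

Step 8
Reactants: 15 2-[4-(benzyloxy)phenyl]-5,7-dihydroxy-3,6,8-trimethoxy-4H-chromen-4-one
Product: 16 5,7-dihydroxy-2-(4-hydroxyphenyl)-3,6,8-trimethoxy-4H-chromen-4-one (target)
Conditions: H2 (1 atm), Pd/C (10 wt% palladium on carbon), EtOAc/MeOH, 20 °C
Reagents that add atoms: none
Why: hydrogenolysis of the single benzyl aryl ether; the aryl methyl ethers and the tetrasubstituted C2=C3 bond are inert, and 15 is crystallised first to remove sulfur by-products of step 7.

**Compound list**
1 | methyl methoxyacetate | COCC(=O)OC | starting material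
2 | methyl 2,4-dimethoxy-3-oxobutanoate (racemic) | COCC(=O)C(OC)C(=O)OC | intermediate
3 | chlorotrimethylsilane | C[Si](C)(C)Cl | starting material
4 | methyl 2,4-dimethoxy-3-(trimethylsilyloxy)but-2-enoate (geometry not defined) | COCC(O[Si](C)(C)C)=C(OC)C(=O)OC | intermediate
5 | (3Z)-1,2,4-trimethoxy-1,3-bis(trimethylsilyloxy)buta-1,3-diene (geometry at C1=C2 not defined) | CO/C=C(\O[Si](C)(C)C)C(OC)=C(OC)O[Si](C)(C)C | intermediate
6 | methyl phenyl sulfoxide (racemic) | CS(=O)c1ccccc1 | starting material
7 | 1-methoxy-3-(phenylsulfinyl)propan-2-one (racemic) | COCC(=O)CS(=O)c1ccccc1 | intermediate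
8 | N,N-dimethylformamide dimethyl acetal | COC(OC)N(C)C | starting material
9 | 4-(dimethylamino)-1-methoxy-3-(phenylsulfinyl)but-3-en-2-one (racemic) | COCC(=O)C(=CN(C)C)S(=O)c1ccccc1 | intermediate
10 | 4-(benzyloxy)benzoyl chloride | O=C(Cl)c1ccc(OCc2ccccc2)cc1 | starting material
11 | 1-[4-(benzyloxy)phenyl]-5-(dimethylamino)-2-methoxy-4-(phenylsulfinyl)pent-4-ene-1,3-dione | COC(C(=O)c1ccc(OCc2ccccc2)cc1)C(=O)C(=CN(C)C)S(=O)c1ccccc1 | intermediate (not isolated)
12 | 2-[4-(benzyloxy)phenyl]-3-methoxy-5-(phenylsulfinyl)-4H-pyran-4-one (racemic) | COc1c(-c2ccc(OCc3ccccc3)cc2)occ(S(=O)c2ccccc2)c1=O | intermediate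
13 | 2-[4-(benzyloxy)phenyl]-3,5,6,8-tetramethoxy-4a-(phenylsulfinyl)-5,7-bis(trimethylsilyloxy)-4a,5,8,8a-tetrahydro-4H-chromen-4-one (cis-fused, racemic, other centres uncontrolled) | COC1=C(c2ccc(OCc3ccccc3)cc2)OC2C(OC)C(O[Si](C)(C)C)=C(OC)C(OC)(O[Si](C)(C)C)C2(S(=O)c2ccccc2)C1=O | intermediate (not isolated)
14 | 2-[4-(benzyloxy)phenyl]-3,5,6,8-tetramethoxy-5,7-bis(trimethylsilyloxy)-5,8-dihydro-4H-chromen-4-one | COC1=C(c2ccc(OCc3ccccc3)cc2)OC2=C(C1=O)C(OC)(O[Si](C)(C)C)C(OC)=C(O[Si](C)(C)C)C2OC | intermediate (not isolated)
15 | 2-[4-(benzyloxy)phenyl]-5,7-dihydroxy-3,6,8-trimethoxy-4H-chromen-4-one | COc1c(O)c(OC)c2oc(-c3ccc(OCc4ccccc4)cc3)c(OC)c(=O)c2c1O | intermediate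
16 | 5,7-dihydroxy-2-(4-hydroxyphenyl)-3,6,8-trimethoxy-4H-chromen-4-one | COc1c(O)c(OC)c2oc(-c3ccc(O)cc3)c(OC)c(=O)c2c1O | target

**Step count**
Total steps: 8. Longest linear sequence: 5 steps (steps 4, 5, 6, 7, 8; the diene branch, steps 1, 2, 3, 7, 8, is equally long).

**Steps most likely to fail**

1. Step 7 (proposed new method). The cycloaddition may stop after the first C–C bond at an open Michael-type adduct. The pyranone ring may open by loss of its ring oxygen from C8a. The hindered diene may not engage the sulfinyl alkene before the sulfoxide eliminates. The fallback uses known reaction types and builds ring A first and ring C last. It sets out from diene 5, whose nucleophilic C4 is acylated with methyl 3-chloro-3-oxopropanoate (CH2Cl2, −78 to 20 °C, then dilute HCl) to give dimethyl 2,4-dimethoxy-3,5-dioxoheptanedioate F1. Dieckmann cyclisation of C6 onto the C1 ester (Mg(OMe)2 or NaOMe, MeOH, reflux) and enolisation should give methyl 2,4,6-trihydroxy-3,5-dimethoxybenzoate F2. Saponification and decarboxylation (aqueous NaOH under N2, then HCl, 80 °C) should give 2,4-dimethoxybenzene-1,3,5-triol F3, which has a mirror plane through C3 and C6 and a single free ring position. Thermal cyclocondensation of F3 (neat or in Ph2O, 200 to 220 °C, a Simonis/Mentzer-type chromone synthesis) with methyl 3-[4-(benzyloxy)phenyl]-2-methoxy-3-oxopropanoate F4 (from the lithium enolate of 1 and acid chloride 10) comes back to the route at 15.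

2. Step 6. The lithium enolate may be O-acylated instead of C-acylated, and the acid chloride may attack the sulfinyl oxygen. The fallback introduces the aroyl group first, with an ester, and the one-carbon unit last. It sets out from 7, whose dianion (LiN(iPr)2, 3 equiv, THF, −78 to 0 °C) is acylated at the CH2OMe carbon by methyl 4-(benzyloxy)benzoate to give 1-[4-(benzyloxy)phenyl]-2-methoxy-4-(phenylsulfinyl)butane-1,3-dione F5. Condensation of F5 with 8 at its only methylene gives 11, where the fallback comes back to the route; 11 closes to 12 on acidification as in step 6.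

3. Step 3. Possible failures are C-silylation, incomplete γ-deprotonation, formation of the 3E isomer (methoxy group on the inner side of the diene, which would block the cycloaddition) and hydrolysis of the diene on handling. The fallback replaces the silyl diene by an anionic annulation. It sets out from 4, whose lithium dienolate (LiN(iPr)2, THF, −78 °C) is not silylated but added to pyranone 12. Conjugate addition at C6 followed by Dieckmann closure of the C5 carbanion onto the ester (a Michael–Dieckmann annulation of the Staunton–Weinreb type) and acidic work-up should give 2-[4-(benzyloxy)phenyl]-3,6,8-trimethoxy-4a-(phenylsulfinyl)-4a,8a-dihydro-4H-chromene-4,5,7(6H,8H)-trione F6. Warming F6 in toluene (80 °C) eliminates benzenesulfenic acid and the product enolises to 15, where the fallback comes back to the route.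

Further compounds
F1 | step 7 | dimethyl 2,4-dimethoxy-3,5-dioxoheptanedioate | COC(=O)C(OC)C(=O)C(OC)C(=O)CC(=O)OC
F2 | step 7 | methyl 2,4,6-trihydroxy-3,5-dimethoxybenzoate | COC(=O)c1c(O)c(OC)c(O)c(OC)c1O
F3 | step 7 | 2,4-dimethoxybenzene-1,3,5-triol | COc1c(O)cc(O)c(OC)c1O
F4 | step 7 | methyl 3-[4-(benzyloxy)phenyl]-2-methoxy-3-oxopropanoate | COC(=O)C(OC)C(=O)c1ccc(OCc2ccccc2)cc1
F5 | step 6 | 1-[4-(benzyloxy)phenyl]-2-methoxy-4-(phenylsulfinyl)butane-1,3-dione | COC(C(=O)c1ccc(OCc2ccccc2)cc1)C(=O)CS(=O)c1ccccc1
F6 | step 3 | 2-[4-(benzyloxy)phenyl]-3,6,8-trimethoxy-4a-(phenylsulfinyl)-4a,8a-dihydro-4H-chromene-4,5,7(6H,8H)-trione | COC1=C(c2ccc(OCc3ccccc3)cc2)OC2C(OC)C(=O)C(OC)C(=O)C2(S(=O)c2ccccc2)C1=O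
A1 | direct plan | kaempferol | O=c1c(O)c(-c2ccc(O)cc2)oc2cc(O)cc(O)c12
A2 | direct plan | kaempferol 7,4'-dibenzyl ether | O=c1c(O)c(-c2ccc(OCc3ccccc3)cc2)oc2cc(OCc3ccccc3)cc(O)c12
A3 | direct plan | kaempferol 7,4'-dibenzyl 3-methyl ether | COc1c(-c2ccc(OCc3ccccc3)cc2)oc2cc(OCc3ccccc3)cc(O)c2c1=O
A4 | direct plan | 6,8-dibromokaempferol 7,4'-dibenzyl 3-methyl ether | COc1c(-c2ccc(OCc3ccccc3)cc2)oc2c(Br)c(OCc3ccccc3)c(Br)c(O)c2c1=O
A5 | direct plan | 6,8-dimethoxykaempferol 7,4'-dibenzyl 3-methyl ether | COc1c(-c2ccc(OCc3ccccc3)cc2)oc2c(OC)c(OCc3ccccc3)c(OC)c(O)c2c1=O
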